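(The earlier runs and the new flask stem from a simulated flask with constants of no real substance; scatter was added.)

Turn the question round.

| setting | west | south-west | ash | cedar | larch | maple | birch |
|---|---|---|---|---|---|---|---|
| substrate | 0.0020 M | 0.0020 M | 0.0020 M | 0.0020 M | 0.0020 M | 0.0020 M | 0.0020 M |
| partner | 0.34 equiv | 4.9 equiv | 1.05 equiv | 4.20 equiv | 0.260 equiv | 2.10 equiv | 1.60 equiv |
| temperature | −35 °C | −20 °C | −20 °C | −20 °C | −20 °C | −20 °C | −20 °C |
| remark | run made earlier | run made earlier |  |  |  |  |  |
| time |  |  | 2.0 min | 2.0 min | 2.0 min | 2.0 min | 2.0 min |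

| run | time / s | product / % |
|---|---|---|
| west | 20.0 | 0 |
| west | 25.0 | 0 |
| west | 40.0 | 0 |
| west | 60.0 | 0 |
| west | 120 | 1 |
| south-west | 10.0 | 2 |
| south-west | 12.0 | 0 |
| south-west | 20.0 | 4 |
| south-west | 30.0 | 9 |
| south-west | 50.0 | 14 |
| south-west | 60.0 | 19 |

(scatter of a reading: 1.5 percentage points)

* the flasks put in order of amount of product, in percent of the substrate charged, best first, at 2.0 min (ash / cedar / larch / maple / birch)
* the amount of product, in percent of the substrate charged of the flask you put first, at 2.0 min
* the amount of product, in percent of the substrate charged of the flask you put last, at 2.0 min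

- steps that have been proposed: substrate <-> intermediate A; substrate <-> intermediate B; substrate + partner <-> intermediate C; partner + intermediate B <-> intermediate D; intermediate D <-> product; intermediate A <-> intermediate B

Ask what would have to be true for a flask with less partner to beat one with more at the same time. Take as the zero of the scale the case where every equivalent of partner gives the same product, so that the order follows the charges. A pair then reverses when product per equivalent falls, from the poorer flask to the richer, by more than their charge ratio. Birch and maple stand closest, so call 1.31 the crossing ratio, the fall in product per equivalent at which birch would overtake maple.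

Now measure the distance. Run the south-west reading of 19% at 60.0 s straight on to 2.0 min and scale it by charge: maple gets 16.3% and birch 12.4%, each carrying the scatter of that reading. The two runs differ in both charge and temperature, so they show no curve in partner. The proposed step from substrate and partner to intermediate C could bend the line, and for birch to pass maple the bend must exceed the crossing ratio. In larch the partner, at 0.260 equiv, is by charge the limiting reagent. Commit to the order of the charges, with cedar at 32.6% and larch at 2.02%.

The forecast, “Assuming roughly first order in partner”, gave cedar > maple > birch > ash > larch, with 30% and 2.5%, where my line gives 32.6% and 2.02%.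

The flasks give cedar > maple > birch > ash > larch, with cedar at 24.6% and larch at 3.76%.

    substrate ⇌ intermediate A (K = 0.540, k = 0.0150 s⁻¹, Ea = 74.0 kJ mol⁻¹, ΔH = −10.0 kJ mol⁻¹)
    substrate ⇌ intermediate B (K = 0.460, k = 0.160 s⁻¹, Ea = 65.0 kJ mol⁻¹, ΔH = −77.0 kJ mol⁻¹)
    substrate + partner ⇌ intermediate C (K = 1000 L mol⁻¹, k = 5.20 L mol⁻¹ s⁻¹, Ea = 37.0 kJ mol⁻¹, ΔH = −13.0 kJ mol⁻¹)
    partner + intermediate B ⇌ intermediate D (K = 960 L mol⁻¹, k = 13.0 L mol⁻¹ s⁻¹, Ea = 48.0 kJ mol⁻¹, ΔH = −15.0 kJ mol⁻¹)
    intermediate D ⇌ product (K = 2.30, k = 0.0180 s⁻¹, Ea = 68.0 kJ mol⁻¹, ΔH = −30.0 kJ mol⁻¹)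
    intermediate A ⇌ intermediate B (k = 0.130 s⁻¹, Ea = 70.0 kJ mol⁻¹)
    (constants at −20 °C)

Cedar lies 8.0 percentage points under my line, and at 2.00 min it holds 46.4% as intermediate C, more than its product. From birch to maple, product per equivalent falls by a factor of 1.13, less than the crossing ratio. At 20.0 min, with maple at 31.5% and birch at 28.4%, that fall is 1.18.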